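**Plan**
The retrosynthesis first cuts the C3–Br bond (electrophilic bromination comes last), then the N1–S bond of a mesyl protecting group, then the N1–C2 bond of the pyrrole ring.
C2 is bonded to both N1 and a bromine, so it is the CBr2 carbon of an N-mesyl 2-(2,2-dibromovinyl)anilide: one vinylic bromide leaves on ring closure and the other remains as the C2 bromine.
Further cuts are the C2=C3 double bond (dibromo-olefination of an aldehyde), the C7a–N1 bond (SNAr on an ortho-fluorobenzaldehyde) and the C3a–C3 bond (formylation of an aryllithium). These lead back to 1,4-dibromo-2-fluorobenzene, which already carries the C4 and C7 bromines in the right places.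
Forward order: the benzene ring is bought; C3, N1 and C2 are attached in turn; the pyrrole ring is the only ring formed (step 4); C3 is brominated at the end.
Stereochemistry: the target is achiral, with no stereocentre and no configured double bond, so nothing has to be controlled.

Key step: step 4

Remark: the ring closure is written as elimination to the 1-bromoalkyne followed by 5-endo-dig addition; direct addition–elimination at the CBr2 carbon would give the same product.

**Step 1**
Reactants: 1 1,4-dibromo-2-fluorobenzene; 2 N,N-dimethylformamide
Product: 5 3,6-dibromo-2-fluorobenzaldehyde, via 3,6-dibromo-2-fluorophenyllithium 3 (not isolated), via lithium hemiaminal alkoxide 4 (not isolated)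
Conditions: LiN(iPr)2 (1.05 equiv), THF, −78 °C; DMF, −78 °C; aq. HCl
Reagents that add atoms: N,N-dimethylformamide, CN(C)C=O
Why: Directed ortho-lithiation followed by formylation: the C–H flanked by fluorine and bromine is by far the most acidic site of 1, so the amide base removes it without bromine–lithium exchange, and the aryllithium, kept cold to prevent aryne formation, is trapped by DMF, which fixes the substitution pattern unambiguously.

**Step 2**
Reactants: 5 3,6-dibromo-2-fluorobenzaldehyde; 6 methanesulfonamide
Product: 7 N-(3,6-dibromo-2-formylphenyl)methanesulfonamide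
Conditions: MsNH2 (1.5 equiv), K2CO3 (2.5 equiv), DMSO, 80 °C; aq. HCl
Reagents that add atoms: methanesulfonamide, CS(N)(=O)=O
Why: Nucleophilic aromatic substitution (SNAr): the fluoride ortho to the formyl group, further activated by both ring bromines, should be displaced by the sulfonamide anion much faster than the ortho bromide, while the non-enolisable aldehyde tolerates carbonate and the product rests as its unreactive N-anion until acidification.

**Step 3**
Reactants: 7 N-(3,6-dibromo-2-formylphenyl)methanesulfonamide; 8 carbon tetrabromide
Product: 9 N-[3,6-dibromo-2-(2,2-dibromovinyl)phenyl]methanesulfonamide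
Conditions: CBr4 (2 equiv), PPh3 (4 equiv), CH2Cl2, 0 °C; then 7, 0 °C to rt
Reagents that add atoms: carbon tetrabromide, BrC(Br)(Br)Br
Why: Ramirez dibromo-olefination (first half of the Corey–Fuchs sequence): pre-formed Ph3P=CBr2 converts the aldehyde into the 1,1-dibromoalkene by a Wittig reaction, the excess of ylide offsetting partial protonation by the sulfonamide N–H in the way unprotected ortho-hydroxybenzaldehydes are handled, and the aryl bromides and the sulfonyl group are inert to the reagent.

**Step 4**
Reactants: 9 N-[3,6-dibromo-2-(2,2-dibromovinyl)phenyl]methanesulfonamide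
Product: 11 2,4,7-tribromo-1-(methylsulfonyl)indole, via bromoalkynyl sulfonamide 10 (not isolated)
Conditions: Cs2CO3 (2.5 equiv), DMF, 60 °C
Reagents that add atoms: none
Why: Cs2CO3 deprotonates the acidic sulfonamide N–H and removes HBr from the dibromoalkene (anti elimination of the vinylic hydrogen and the bromide trans to it) to give 1-bromoalkyne 10, whose nitrogen anion adds to the bromine-bearing alkyne carbon, after which the C3 carbanion is protonated by hydrogencarbonate. The closest known reaction type is the transition-metal-free, carbonate- or fluoride-promoted cyclisation of N-sulfonyl 2-(2,2-dibromovinyl)anilines to 2-bromoindoles. The pyrrole ring closes in a 5-endo-dig mode, with N1–C2 as the only new skeletal bond. No stereocentre is created. The step needs chemoselectivity, namely loss of exactly one vinylic bromide with the two aryl bromides and the new C2 bromide left in place; this is secured because only the CBr2 terminus can react by elimination–addition, no transition metal is present to insert into C(sp2)–Br bonds, and the N-sulfonyl 2-bromoindole formed has neither an N–H nor a vinylic hydrogen left for a second elimination. Attack at the bromine-bearing carbon and not at the aryl-bearing one follows from geometry, since only that carbon can be reached in a five-membered transition state.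

**Step 5**
Reactants: 11 2,4,7-tribromo-1-(methylsulfonyl)indole
Product: 12 2,4,7-tribromo-1H-indole
Conditions: NaOH (2 M aq.), THF/MeOH, 40 °C; aq. NH4Cl
Reagents that add atoms: none
Why: Base-mediated N-desulfonylation: hydroxide attacks sulfur and expels the indolide, a good leaving group here because three bromines stabilise it, while the aryl and C2 bromides should not be displaced under these mild conditions and the neutral work-up spares the acid-sensitive 2-bromoindole.

**Step 6**
Reactants: 12 2,4,7-tribromo-1H-indole; 13 N-bromosuccinimide
Product: 14 2,3,4,7-tetrabromo-1H-indole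
Conditions: NBS (1.0 equiv), DMF, 0 °C, dark
Reagents that add atoms: N-bromosuccinimide, O=C1CCC(=O)N1Br
Why: Electrophilic aromatic substitution: C3 is the only free pyrrole position and the most nucleophilic carbon of the N–H indole, whereas the benzo ring is deactivated by its two bromines, so one equivalent of NBS should brominate C3 alone.

**Compound list**
1 | 1,4-dibromo-2-fluorobenzene | Fc1cc(Br)ccc1Br | starting material
2 | N,N-dimethylformamide | CN(C)C=O | starting material
3 | 3,6-dibromo-2-fluorophenyllithium | [Li]c1c(F)c(Br)ccc1Br | intermediate
4 | lithium (3,6-dibromo-2-fluorophenyl)(dimethylamino)methanolate (racemic, transient) | [Li]OC(N(C)C)c1c(F)c(Br)ccc1Br | intermediate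
5 | 3,6-dibromo-2-fluorobenzaldehyde | O=Cc1c(F)c(Br)ccc1Br | intermediate
6 | methanesulfonamide | CS(N)(=O)=O | starting material
7 | N-(3,6-dibromo-2-formylphenyl)methanesulfonamide | CS(=O)(=O)Nc1c(Br)ccc(Br)c1C=O | intermediate
8 | carbon tetrabromide | BrC(Br)(Br)Br | starting material
9 | N-[3,6-dibromo-2-(2,2-dibromovinyl)phenyl]methanesulfonamide | CS(=O)(=O)Nc1c(Br)ccc(Br)c1C=C(Br)Br | intermediate
10 | N-[3,6-dibromo-2-(bromoethynyl)phenyl]methanesulfonamide (present as its N-anion) | CS(=O)(=O)Nc1c(Br)ccc(Br)c1C#CBr | intermediate
11 | 2,4,7-tribromo-1-(methylsulfonyl)indole | CS(=O)(=O)n1c(Br)cc2c(Br)ccc(Br)c21 | intermediate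
12 | 2,4,7-tribromo-1H-indole | Brc1cc2c(Br)ccc(Br)c2[nH]1 | intermediate
13 | N-bromosuccinimide | O=C1CCC(=O)N1Br | starting material
14 | 2,3,4,7-tetrabromo-1H-indole | Brc1[nH]c2c(Br)ccc(Br)c2c1Br | target

**Step count and risks**
Total step count: 6. Longest linear sequence: 6 steps (1 → 5 → 7 → 9 → 11 → 12 → 14).

Steps most likely to fail:

Step 3. The acidic sulfonamide N–H may protonate the dibromomethylene ylide, and the aldehyde, flanked by the sulfonamide and a bromine, may add the bulky ylide slowly, so the olefination could stall. The fallback masks the N–H first. From 7, Boc2O with DMAP and Et3N in MeCN should give tert-butyl N-(3,6-dibromo-2-formylphenyl)-N-(methylsulfonyl)carbamate F1, which has no acidic proton. Ramirez olefination (CBr4, PPh3, CH2Cl2, 0 °C) should then give tert-butyl N-[3,6-dibromo-2-(2,2-dibromovinyl)phenyl]-N-(methylsulfonyl)carbamate F2. TFA in CH2Cl2 removes the Boc group and returns to the route at 9.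

Step 2. Displacement of fluoride by the weakly nucleophilic sulfonamide anion at a doubly flanked carbon may be slow, leaving room for reversible addition to the formyl group or attack at the ortho bromide. The fallback brings nitrogen in with a small, strong nucleophile and sulfonylates afterwards. From 5, NaN3 in DMSO at 40 °C should give 2-azido-3,6-dibromobenzaldehyde F3. Reduction of the azide with SnCl2·2H2O in MeOH should give 2-amino-3,6-dibromobenzaldehyde F4. MsCl in pyridine then returns to the route at 7.

Step 4. The sulfonamide anion, hindered and deactivated by the neighbouring bromine, may close too slowly, so the reaction could stop at the bromoalkyne or lose it to hydration and oligomerisation. The fallback gives up the CBr2 closure and installs both pyrrole bromines electrophilically. From 7, Bestmann–Ohira homologation (dimethyl (1-diazo-2-oxopropyl)phosphonate, K2CO3, MeOH) should give N-(3,6-dibromo-2-ethynylphenyl)methanesulfonamide F5. Cu(OAc)2-catalysed 5-endo-dig hydroamination in 1,2-dichloroethane at 70 °C should give 4,7-dibromo-1-(methylsulfonyl)indole F6. Aqueous NaOH in THF/MeOH frees 4,7-dibromo-1H-indole F7. Two equivalents of NBS in DMF brominate C3 and then C2 by way of 3,4,7-tribromo-1H-indole F8, returning to the route at 14.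

**Further compounds**
F1 | step 3 | tert-butyl N-(3,6-dibromo-2-formylphenyl)-N-(methylsulfonyl)carbamate | CC(C)(C)OC(=O)N(c1c(Br)ccc(Br)c1C=O)S(C)(=O)=O
F2 | step 3 | tert-butyl N-[3,6-dibromo-2-(2,2-dibromovinyl)phenyl]-N-(methylsulfonyl)carbamate | CC(C)(C)OC(=O)N(c1c(Br)ccc(Br)c1C=C(Br)Br)S(C)(=O)=O
F3 | step 2 | 2-azido-3,6-dibromobenzaldehyde | [N-]=[N+]=Nc1c(Br)ccc(Br)c1C=O
F4 | step 2 | 2-amino-3,6-dibromobenzaldehyde | Nc1c(Br)ccc(Br)c1C=O
F5 | step 4 | N-(3,6-dibromo-2-ethynylphenyl)methanesulfonamide | CS(=O)(=O)Nc1c(Br)ccc(Br)c1C#C
F6 | step 4 | 4,7-dibromo-1-(methylsulfonyl)indole | CS(=O)(=O)n1ccc2c(Br)ccc(Br)c21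
F7 | step 4 | 4,7-dibromo-1H-indole | Brc1ccc(Br)c2[nH]ccc12
F8 | step 4 | 3,4,7-tribromo-1H-indole | Brc1c[nH]c2c(Br)ccc(Br)c12
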